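**Strategy**

Everything rests on cutting the C4–C5 bond of the furanone ring (ring A). C5, the only stereocentre, is a secondary carbinol carbon next to C4, and C2, C3 and C4 correspond to the ester carbon and the two sp carbons of a propiolate. A chiral catalyst assembled from Me2Zn and the ProPhenol ligand adds the zinc acetylide of methyl propiolate to (benzyloxy)acetaldehyde, so one operation makes the C4–C5 bond and fixes C5 from two achiral, purchased partners. The adduct carries C2 to C6 at their final oxidation levels; methanol addition with lactonization, enol ether hydrolysis, C3 acylation and debenzylation complete the target.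

Key step: step 1

Numbering used below: ring A is O1, C2 (lactone carbonyl), C3, C4, C5; C6 is the exocyclic CH2O carbon. The target and 10 are drawn as their 4-hydroxy enol tautomers.

Assumption: (R,R)-ProPhenol is taken as the ligand enantiomer that sends the acetylide to the Re face of 2, a sense inferred from unbranched aliphatic aldehydes and not certain for this substrate; the configuration of 4 is to be confirmed by Mosher ester analysis before scale-up, and the antipodal ligand is used if the opposite carbinol forms.

**Route**

Step 1
Reactants: 1 methyl propiolate; 2 (benzyloxy)acetaldehyde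
Product: 4 methyl (R)-5-(benzyloxy)-4-hydroxypent-2-ynoate, via methylzinc acetylide 3 (not isolated)
Conditions: (R,R)-ProPhenol (20 mol%), Ph3P=O (40 mol%), Me2Zn (3 equiv), 1 (3 equiv), toluene, 0 °C, 1 h; then 2 (freshly distilled, slow addition), 4 °C, 48 h; aq NH4Cl
Reagents that add atoms: none
Why: Me2Zn metalates 1 to alkynylzinc 3 and, with the ligand, forms a two-zinc catalyst in which one zinc activates the aldehyde oxygen while the other passes the alkynyl group to the carbonyl carbon, and aqueous NH4Cl then frees 4. The closest known reaction type is the ProPhenol-mediated enantioselective addition of methyl propiolate to aldehydes, for which unbranched and α-alkoxy aldehydes are documented but demanding substrates. No ring closes; only the C4–C5 bond (target numbering) is made. The new stereocentre is set purely by the catalyst, whose pocket presents the Re face of the carbonyl to the acetylide, giving the R carbinol that becomes S at C5 of the target when the ring changes the CIP priorities. The step needs enantioface selectivity and 1,2-addition in preference to self-aldolization of 2 or methyl transfer; these are secured by the low nucleophilicity of Me2Zn, the pre-formed excess acetylide, the Ph3P=O additive, low temperature and slow addition of 2, while the benzyl ether is only a weak monodentate donor that should not outcompete the ligand.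

Step 2
Reactants: 4 methyl (R)-5-(benzyloxy)-4-hydroxypent-2-ynoate
Product: 6 (S)-5-[(benzyloxy)methyl]-4-methoxyfuran-2(5H)-one, via E-methoxy enoate 5 (not isolated)
Conditions: NaOMe (0.3 equiv), MeOH, 0 °C to rt; AcOH quench
Reagents that add atoms: methanol (solvent and nucleophile, activated by NaOMe), SMILES CO
Why: Methoxide-catalysed oxa-Michael addition of methanol at the β-carbon of the ynoate gives the β-methoxy enoate, whose Z and E forms interconvert by reversible methoxide addition, and the E isomer 5 is drained by lactonization (5-exo-trig acyl substitution by the carbinol oxygen) to the methyl tetronate, a known tetronate synthesis from 4-hydroxy-2-ynoates in which no bond at the stereocentre is broken, so the configuration is retained (S by CIP in the ring).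

Step 3
Reactants: 6 (S)-5-[(benzyloxy)methyl]-4-methoxyfuran-2(5H)-one
Product: 7 (S)-5-[(benzyloxy)methyl]-4-hydroxyfuran-2(5H)-one
Conditions: 6 M aq HCl/1,4-dioxane (1:1), 70 °C, monitored; extraction into aq NaHCO3, re-acidification
Reagents that add atoms: water, SMILES O
Why: Acid-catalysed hydrolysis of a vinylogous carbonate (addition of water at C4 and loss of methanol) is the classical conversion of methyl tetronates into tetronic acids; the alkyl benzyl ether should tolerate hot aqueous HCl for the time needed, C5 is not involved, and the acidic product is purified by bicarbonate extraction.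

Step 4
Reactants: 7 (S)-5-[(benzyloxy)methyl]-4-hydroxyfuran-2(5H)-one; 8 13-methyltetradecanoic acid
Product: 10 (S)-5-[(benzyloxy)methyl]-4-hydroxy-3-(13-methyltetradecanoyl)furan-2(5H)-one, via enol ester 9 (not isolated)
Conditions: 8 (1.1 equiv), DCC (1.2 equiv), DMAP (0.3 equiv), Et3N (1.2 equiv), CH2Cl2, 0 °C to rt; filtration, 1 M HCl wash
Reagents that add atoms: none
Why: Carbodiimide activation of 8 (Steglich conditions) acylates the 4-hydroxyl to enol ester 9, and DMAP then relays the acyl group from oxygen to C3 (Fries-type 1,3-acyl shift), driven by formation of the strongly acidic, hydrogen-bonded 3-acyltetronic acid; this one-pot 3-acylation is standard for 5-substituted tetronic acids and fatty acids and leaves C5 untouched.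

Step 5
Reactants: 10 (S)-5-[(benzyloxy)methyl]-4-hydroxy-3-(13-methyltetradecanoyl)furan-2(5H)-one
Product: 11 (S)-4-hydroxy-5-(hydroxymethyl)-3-(13-methyltetradecanoyl)furan-2(5H)-one
Conditions: H2 (1 atm), Pd/C (10 wt% palladium on carbon), EtOAc, rt
Reagents that add atoms: none
Why: Heterogeneous hydrogenolysis cleaves the primary benzyl ether, whereas the 3-acyl-4-hydroxybutenolide is a cross-conjugated, chelated tricarbonyl enol that should resist hydrogenation at 1 atm and room temperature, so the target is released with C5 unchanged.

**Compound list**

1 | methyl propiolate | C#CC(=O)OC | starting material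
2 | (benzyloxy)acetaldehyde | O=CCOCc1ccccc1 | starting material
3 | methyl 3-(methylzincio)prop-2-ynoate (methylzinc acetylide of 1, not isolated) | C[Zn]C#CC(=O)OC | intermediate
4 | methyl (R)-5-(benzyloxy)-4-hydroxypent-2-ynoate | COC(=O)C#C[C@H](COCc1ccccc1)O | intermediate
5 | methyl (2E,4S)-5-(benzyloxy)-4-hydroxy-3-methoxypent-2-enoate (not isolated) | COC(=O)/C=C(/OC)[C@H](COCc1ccccc1)O | intermediate
6 | (S)-5-[(benzyloxy)methyl]-4-methoxyfuran-2(5H)-one | COC1=CC(=O)O[C@H]1COCc2ccccc2 | intermediate
7 | (S)-5-[(benzyloxy)methyl]-4-hydroxyfuran-2(5H)-one | OC1=CC(=O)O[C@H]1COCc2ccccc2 | intermediate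
8 | 13-methyltetradecanoic acid | CC(C)CCCCCCCCCCCC(=O)O | starting material
9 | (S)-2-[(benzyloxy)methyl]-5-oxo-2,5-dihydrofuran-3-yl 13-methyltetradecanoate (not isolated) | CC(C)CCCCCCCCCCCC(=O)OC1=CC(=O)O[C@H]1COCc2ccccc2 | intermediate
10 | (S)-5-[(benzyloxy)methyl]-4-hydroxy-3-(13-methyltetradecanoyl)furan-2(5H)-one | CC(C)CCCCCCCCCCCC(=O)C1=C(O)[C@H](COCc2ccccc2)OC1=O | intermediate
11 | (S)-4-hydroxy-5-(hydroxymethyl)-3-(13-methyltetradecanoyl)furan-2(5H)-one | CC(C)CCCCCCCCCCCC(=O)C1=C(O)[C@H](CO)OC1=O | target

**Step count and risks**

Total step count: 5. Longest linear sequence: 5 steps (1 and 2 to 11).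

Steps most likely to fail:

1. Step 1. The risk is insufficient enantioface discrimination, because the ether oxygen of 2 can bind zinc and open a less selective pathway, together with self-aldol consumption of the aldehyde. Fallback: setting out from 1 and 2, the stereocentre is set by reagent-controlled reduction instead of addition. LiN(SiMe3)2 in THF at −78 °C would convert 1 into methyl 3-lithioprop-2-ynoate F1, which would add to 2 to give racemic methyl 5-(benzyloxy)-4-hydroxypent-2-ynoate F2. Dess–Martin oxidation in CH2Cl2 would give methyl 5-(benzyloxy)-4-oxopent-2-ynoate F3. Midland reduction with (S)-Alpine-Borane (from (−)-α-pinene), a reagent known for 4-oxo-2-ynoates in which the alkyne acts as the small group, should then return the R carbinol, rejoining the route at 4.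

2. Step 3. The risk is incomplete hydrolysis of the robust methyl enol ether under conditions mild enough to keep the benzyl ether, or partial debenzylation if the acid is forced. Fallback: setting out from 4, an enol ether that cleaves under mild acid is installed in place of the methyl ether. NaH (0.3 equiv) and 4-methoxybenzyl alcohol (5 equiv) in THF at 0 °C, with 4 Å molecular sieves to take up the methanol released, would add the alcohol to the ynoate to give methyl (2E,4S)-5-(benzyloxy)-4-hydroxy-3-[(4-methoxybenzyl)oxy]pent-2-enoate F4. This should lactonize in the flask to (S)-5-[(benzyloxy)methyl]-4-[(4-methoxybenzyl)oxy]furan-2(5H)-one F5. TFA with Et3SiH in CH2Cl2 at 0 °C would then remove the 4-methoxybenzyl group, the silane reducing the benzylic cation before it can alkylate C3, and the route is rejoined at 7.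

3. Step 2. The risk is base-mediated erosion of enantiopurity, either by propargyl–allenyl isomerization of 4 before addition or by deprotonation at C5 of the tetronate followed by β-elimination of benzyl alcohol. Fallback: setting out from 4, the ring is built with a neutral amine nucleophile instead of an alkoxide. Pyrrolidine (1.5 equiv) in MeOH at rt would give methyl (2E,4R)-5-(benzyloxy)-4-hydroxy-3-(pyrrolidin-1-yl)pent-2-enoate F6, which should lactonize to (R)-5-[(benzyloxy)methyl]-4-(pyrrolidin-1-yl)furan-2(5H)-one F7. The R descriptors of F6 and F7 reflect a CIP priority change only, not inversion; this amine route to 4-aminobutenolides is known to preserve the carbinol configuration. Hydrolysis of the vinylogous carbamate with 3 M aq HCl/1,4-dioxane at 80 °C would then give the tetronic acid, rejoining the route at 7.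

Further compounds
F1 | step 1 | methyl 3-lithioprop-2-ynoate | [Li]C#CC(=O)OC
F2 | step 1 | racemic methyl 5-(benzyloxy)-4-hydroxypent-2-ynoate | COC(=O)C#CC(O)COCc1ccccc1
F3 | step 1 | methyl 5-(benzyloxy)-4-oxopent-2-ynoate | COC(=O)C#CC(=O)COCc1ccccc1
F4 | step 3 | methyl (2E,4S)-5-(benzyloxy)-4-hydroxy-3-[(4-methoxybenzyl)oxy]pent-2-enoate | COC(=O)/C=C(/OCc1ccc(OC)cc1)[C@H](COCc2ccccc2)O
F5 | step 3 | (S)-5-[(benzyloxy)methyl]-4-[(4-methoxybenzyl)oxy]furan-2(5H)-one | COc1ccc(COC2=CC(=O)O[C@H]2COCc3ccccc3)cc1
F6 | step 2 | methyl (2E,4R)-5-(benzyloxy)-4-hydroxy-3-(pyrrolidin-1-yl)pent-2-enoate | COC(=O)/C=C(/N1CCCC1)[C@H](COCc2ccccc2)O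
F7 | step 2 | (R)-5-[(benzyloxy)methyl]-4-(pyrrolidin-1-yl)furan-2(5H)-one | O=C1C=C(N2CCCC2)[C@H](COCc3ccccc3)O1
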